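**Strategy**

Ring A (C1–C4, the quinone ring) is joined to the benzenoid ring only through the fusion carbons C8a and C4a, an ortho pair lying between the oxygen-bearing carbons C8 and C5. Cutting C1–C8a and C4–C4a therefore leads back to a symmetrical 3,6-dialkoxybenzyne and a furan whose C2 and C5 become C1 and C4 and whose C3 already carries the (R)-configured side chain. A single aryne–furan [4+2] cycloaddition makes both bonds and closes ring A as a 1,4-epoxide. Its precursors are 2-bromo-1,4-bis(methoxymethoxy)benzene, chosen so that the phenols can later be freed with dilute acid, and the silyl ether of (R)-1-(furan-3-yl)-4-methylpent-3-en-1-ol.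

Key step: step 6

Remark: the aryl oxygens are carried as methoxymethyl (MOM) ethers because methyl ethers peri to a quinone carbonyl would need oxidative or strongly Lewis-acidic cleavage that the side chain is unlikely to survive; LiTMP is assumed to be taken from a commercial supply, and the carbinol centre is R throughout (shikonin series).

**Route**

Step 1
Reactants: 1 4-methylpent-3-enoic acid
Product: 3 N-methoxy-N,4-dimethylpent-3-enamide, via acyl imidazole 2 (not isolated)
Conditions: 1,1'-carbonyldiimidazole (1.1 equiv), CH2Cl2, 0 °C to 25 °C; then MeNHOMe·HCl (1.2 equiv), 25 °C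
Reagents that add atoms: N,O-dimethylhydroxylamine hydrochloride, CNOC.Cl
Why: Carbonyldiimidazole amide coupling (acyl imidazole formation, then aminolysis) gives the Weinreb amide under near-neutral conditions that should leave the β,γ-alkene out of conjugation.

Step 2
Reactants: 4 3-bromofuran; 3 N-methoxy-N,4-dimethylpent-3-enamide
Product: 7 1-(furan-3-yl)-4-methylpent-3-en-1-one, via furan-3-yllithium 5 (not isolated), via lithium aminoalkoxide 6 (not isolated)
Conditions: n-BuLi (1.05 equiv per 4), THF, −78 °C; then 3, −78 °C; aq. NH4Cl quench at −78 °C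
Reagents that add atoms: none
Why: Bromine–lithium exchange at −78 °C gives the 3-lithiofuran without migration to C2, and its addition to the amide stops at the chelated tetrahedral adduct (Weinreb ketone synthesis), so the skipped enone is released only on the cold quench.

Step 3
Reactants: 7 1-(furan-3-yl)-4-methylpent-3-en-1-one
Product: 8 (1R)-1-(furan-3-yl)-4-methylpent-3-en-1-ol
Conditions: (S)-Me-CBS oxazaborolidine [(S)-1-methyl-3,3-diphenyltetrahydro-1H,3H-pyrrolo[1,2-c][1,3,2]oxazaborole] (20 mol%), catecholborane (1.5 equiv), toluene, −78 °C; aqueous NaOH work-up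
Reagents that add atoms: none
Why: Corey–Bakshi–Shibata reduction, in which the (S)-oxazaborolidine binds the ketone with the furyl group as the large substituent and directs hydride from catecholborane to one carbonyl face, should set the R carbinol (the sense of acetophenone to (R)-1-phenylethanol), and catecholborane at −78 °C does not hydroborate the alkene.

Step 4
Reactants: 8 (1R)-1-(furan-3-yl)-4-methylpent-3-en-1-ol
Product: 9 tert-butyl{[(1R)-1-(furan-3-yl)-4-methylpent-3-en-1-yl]oxy}dimethylsilane
Conditions: TBSCl (1.2 equiv), imidazole (2.5 equiv), DMF, 25 °C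
Reagents that add atoms: tert-butyldimethylsilyl chloride, CC(C)(C)[Si](C)(C)Cl
Why: Imidazole-promoted silylation of a secondary alcohol gives a TBS ether that tolerates the lithium amide of step 6 and prevents alkoxide addition to the aryne.

Step 5
Reactants: 10 2-bromobenzene-1,4-diol
Product: 11 2-bromo-1,4-bis(methoxymethoxy)benzene
Conditions: MOMCl (2.5 equiv), i-Pr2NEt (3 equiv), CH2Cl2, 0 °C to 25 °C, under N2
Reagents that add atoms: chloromethyl methyl ether, COCCl
Why: O-Alkylation of both phenols (Williamson-type acetal ether formation) gives MOM ethers that survive strong base, assist ortho-lithiation and can be removed later with dilute acid.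

Step 6
Reactants: 11 2-bromo-1,4-bis(methoxymethoxy)benzene; 9 tert-butyl{[(1R)-1-(furan-3-yl)-4-methylpent-3-en-1-yl]oxy}dimethylsilane
Product: 14 tert-butyl({(1R)-1-[5,8-bis(methoxymethoxy)-1,4-dihydro-1,4-epoxynaphthalen-2-yl]-4-methylpent-3-en-1-yl}oxy)dimethylsilane as both bridgehead epimers, via aryllithium 12 (not isolated), via aryne 13 (not isolated)
Conditions: 11 (2.5 equiv), 9 (1.0 equiv), LiTMP (2.6 equiv, added dropwise), THF, −78 °C to 0 °C
Reagents that add atoms: none
Why: LiTMP removes the proton at C3 of 11, the position acidified by bromine and by the neighbouring acetal oxygen, and the aryllithium loses LiBr on warming to give the symmetrical 3,6-dialkoxybenzyne, which the furan diene traps in a concerted suprafacial [4+2] cycloaddition (aryne–furan Diels–Alder reaction, the standard entry to 1,4-dihydro-1,4-epoxynaphthalenes). Ring A is closed intermolecularly in this one event, furan C2 and C5 bonding to the two aryne carbons to give the six-membered carbocycle bridged by the furan oxygen. The two bridgehead stereocentres necessarily form cis to each other; their sense relative to the side-chain centre is not controlled and need not be, because both epimers lose these centres on aromatisation in step 7, while the silyloxy stereocentre lies outside the reacting atoms and carries no acidic hydrogen of consequence. The selectivity needed is chemoselectivity: the symmetry of the aryne removes any regiochemical question, aryne strain makes cycloaddition to the electron-rich furan faster than an ene reaction with the trisubstituted alkene, and the hindered amide together with the excess of 11 should keep amine addition and furan metalation from consuming the limiting furan.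

Step 7
Reactants: 14 tert-butyl({(1R)-1-[5,8-bis(methoxymethoxy)-1,4-dihydro-1,4-epoxynaphthalen-2-yl]-4-methylpent-3-en-1-yl}oxy)dimethylsilane
Product: 17 2-[(1R)-1-{[tert-butyl(dimethyl)silyl]oxy}-4-methylpent-3-en-1-yl]-5,8-bis(methoxymethoxy)naphthalene-1,4-dione, via 2-substituted 1-naphthol 15 (not isolated), via 3-substituted 1-naphthol 16 (not isolated)
Conditions: (+)-camphor-10-sulfonic acid (5 mol%), CH2Cl2, 0 °C; solid NaHCO3, filter, concentrate; then Co(salen) [N,N'-bis(salicylidene)ethylenediamine complex of divalent cobalt, C16H14CoN2O2] (10 mol%), O2 (1 atm), MeCN, 25 °C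
Reagents that add atoms: dioxygen, O=O
Why: Acid-catalysed ionisation of a bridgehead C–O bond (helped by the ortho acetal oxygen on the arene) followed by hydride shift or proton loss is the standard isomerisation of 1,4-epoxy-1,4-dihydronaphthalenes to 1-naphthols, and Co(salen)-catalysed aerobic oxidation of a 1-naphthol with a free para position gives the 1,4-quinone, so both regioisomeric naphthols should converge on one quinone with the remote stereocentre untouched.

Step 8
Reactants: 17 2-[(1R)-1-{[tert-butyl(dimethyl)silyl]oxy}-4-methylpent-3-en-1-yl]-5,8-bis(methoxymethoxy)naphthalene-1,4-dione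
Product: 18 5,8-dihydroxy-2-[(1R)-1-hydroxy-4-methylpent-3-en-1-yl]naphthalene-1,4-dione ((R)-shikonin)
Conditions: 2 N aq. HCl/THF (1:3), 25 °C, dark, under N2
Reagents that add atoms: none
Why: Acid-catalysed acetal hydrolysis of the two MOM ethers, eased by the peri quinone carbonyls that accept the freed phenols as hydrogen-bond donors, and concurrent protodesilylation of the secondary TBS ether should give the naphthazarin, whose carbinol centre and trisubstituted alkene are not expected to react with dilute aqueous acid at room temperature.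

Step 9
Reactants: 19 but-3-yn-1-ol; 20 2-bromopropene
Product: 21 5-methylhex-5-en-3-yn-1-ol
Conditions: PdCl2(PPh3)2 (2 mol%), CuI (4 mol%), Et3N, THF, 25 °C, closed vessel
Reagents that add atoms: none
Why: Sonogashira coupling of a terminal alkyne with a vinyl bromide forms the sp–sp2 bond and tolerates the free primary alcohol.

Step 10
Reactants: 21 5-methylhex-5-en-3-yn-1-ol
Product: 22 5-methylhex-5-en-3-ynoic acid
Conditions: CrO3, H2SO4, H2O/acetone, 0 °C
Reagents that add atoms: water, O (the second carboxyl oxygen enters through the aldehyde hydrate)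
Why: Jones oxidation of a homopropargylic primary alcohol gives the 3-alkynoic acid through the aldehyde hydrate, and the acidic medium avoids the base-induced alkyne-to-allene isomerisation.

Step 11
Reactants: 22 5-methylhex-5-en-3-ynoic acid
Product: 23 (3Z)-5-methylhexa-3,5-dienoic acid
Conditions: H2 (1 atm, stopped at one equivalent), Pd/CaCO3 poisoned with Pb(OAc)2 (Lindlar catalyst), quinoline, EtOAc, 0 °C
Reagents that add atoms: none
Why: Lindlar semi-hydrogenation adds hydrogen syn to the alkyne on the poisoned palladium surface, which fixes the Z geometry at C3–C4 under neutral conditions and should leave the 1,1-disubstituted alkene alone.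

Step 12
Reactants: 18 5,8-dihydroxy-2-[(1R)-1-hydroxy-4-methylpent-3-en-1-yl]naphthalene-1,4-dione; 23 (3Z)-5-methylhexa-3,5-dienoic acid
Product: 24 (1R)-1-(5,8-dihydroxy-1,4-dioxo-1,4-dihydronaphthalen-2-yl)-4-methylpent-3-en-1-yl (3Z)-5-methylhexa-3,5-dienoate (target)
Conditions: N,N'-dicyclohexylcarbodiimide (1.3 equiv), 23 (1.3 equiv), DMAP (0.1 equiv), CH2Cl2, −10 °C to 0 °C
Reagents that add atoms: none
Why: Steglich esterification acylates the secondary side-chain hydroxyl with retention at carbon while the two phenols stay locked in hydrogen bonds to the quinone carbonyls, and low temperature with substoichiometric DMAP should keep the skipped diene from moving into conjugation.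

**Compound list**

1 | 4-methylpent-3-enoic acid | CC(C)=CCC(=O)O | starting material
2 | 1-(1H-imidazol-1-yl)-4-methylpent-3-en-1-one (acyl imidazole) | CC(C)=CCC(=O)n1ccnc1 | intermediate
3 | N-methoxy-N,4-dimethylpent-3-enamide | CC(C)=CCC(=O)N(C)OC | intermediate
4 | 3-bromofuran | Brc1ccoc1 | starting material
5 | furan-3-yllithium | [Li]c1ccoc1 | intermediate
6 | lithium 1-(furan-3-yl)-1-[methoxy(methyl)amino]-4-methylpent-3-en-1-olate | CC(C)=CCC(O[Li])(N(C)OC)c1ccoc1 | intermediate
7 | 1-(furan-3-yl)-4-methylpent-3-en-1-one | CC(C)=CCC(=O)c1ccoc1 | intermediate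
8 | (1R)-1-(furan-3-yl)-4-methylpent-3-en-1-ol | O[C@H](CC=C(C)C)c1ccoc1 | intermediate
9 | tert-butyl{[(1R)-1-(furan-3-yl)-4-methylpent-3-en-1-yl]oxy}dimethylsilane | CC(C)(C)[Si](C)(C)O[C@H](CC=C(C)C)c1ccoc1 | intermediate
10 | 2-bromobenzene-1,4-diol | Oc1ccc(O)c(Br)c1 | starting material
11 | 2-bromo-1,4-bis(methoxymethoxy)benzene | COCOc1ccc(OCOC)c(Br)c1 | intermediate
12 | [2-bromo-3,6-bis(methoxymethoxy)phenyl]lithium | [Li]c1c(Br)c(OCOC)ccc1OCOC | intermediate
13 | 3,6-bis(methoxymethoxy)benzyne | COCOC1=CC=C(OCOC)C#C1 | intermediate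
14 | tert-butyl({(1R)-1-[5,8-bis(methoxymethoxy)-1,4-dihydro-1,4-epoxynaphthalen-2-yl]-4-methylpent-3-en-1-yl}oxy)dimethylsilane, both bridgehead epimers (bridge carbons cis, unassigned) | CC(C)(C)[Si](C)(C)O[C@H](CC=C(C)C)C1=CC2OC1c1c(OCOC)ccc(OCOC)c12 | intermediate
15 | 2-[(1R)-1-{[tert-butyl(dimethyl)silyl]oxy}-4-methylpent-3-en-1-yl]-5,8-bis(methoxymethoxy)naphthalen-1-ol | CC(C)(C)[Si](C)(C)O[C@H](CC=C(C)C)c1ccc2c(OCOC)ccc(OCOC)c2c1O | intermediate
16 | 3-[(1R)-1-{[tert-butyl(dimethyl)silyl]oxy}-4-methylpent-3-en-1-yl]-5,8-bis(methoxymethoxy)naphthalen-1-ol | CC(C)(C)[Si](C)(C)O[C@H](CC=C(C)C)c1cc(O)c2c(OCOC)ccc(OCOC)c2c1 | intermediate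
17 | 2-[(1R)-1-{[tert-butyl(dimethyl)silyl]oxy}-4-methylpent-3-en-1-yl]-5,8-bis(methoxymethoxy)naphthalene-1,4-dione | CC(C)(C)[Si](C)(C)O[C@H](CC=C(C)C)C1=CC(=O)c2c(OCOC)ccc(OCOC)c2C1=O | intermediate
18 | 5,8-dihydroxy-2-[(1R)-1-hydroxy-4-methylpent-3-en-1-yl]naphthalene-1,4-dione ((R)-shikonin) | O[C@H](CC=C(C)C)C1=CC(=O)c2c(O)ccc(O)c2C1=O | intermediate
19 | but-3-yn-1-ol | C#CCCO | starting material
20 | 2-bromopropene | C=C(C)Br | starting material
21 | 5-methylhex-5-en-3-yn-1-ol | C=C(C)C#CCCO | intermediate
22 | 5-methylhex-5-en-3-ynoic acid | C=C(C)C#CCC(=O)O | intermediate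
23 | (3Z)-5-methylhexa-3,5-dienoic acid | C=C(C)/C=C\CC(=O)O | intermediate
24 | (1R)-1-(5,8-dihydroxy-1,4-dioxo-1,4-dihydronaphthalen-2-yl)-4-methylpent-3-en-1-yl (3Z)-5-methylhexa-3,5-dienoate | C=C(C)/C=C\CC(=O)O[C@H](CC=C(C)C)C1=CC(=O)c2c(O)ccc(O)c2C1=O | target

**Step count**

Total steps: 12. Longest linear sequence: 8 steps (steps 1, 2, 3, 4, 6, 7, 8, 12).

**Steps most likely to fail**

Step 6. The process at risk is competition for the aryne and for the limiting furan. The lithium amide may metalate furan 9 at an α-position or add to aryne 13, and aryllithium 12 may add to 13, so that 9 is recovered or arylated instead of undergoing cycloaddition. The fallback generates the same aryne by bromine–lithium exchange, with no amide base or amine present; it sets out from furan 9 and comes back at cycloadduct 14. Commercial 1,4-benzoquinone is treated with Br2 in CHCl3 to give 5,6-dibromocyclohex-2-ene-1,4-dione F1. F1 is enolised with cold concentrated H2SO4 to 2,3-dibromobenzene-1,4-diol F2, which is protected with MOMCl and i-Pr2NEt as 2,3-dibromo-1,4-bis(methoxymethoxy)benzene F3. Slow addition of n-BuLi to F3 and 9 in toluene at −78 °C, then warming, should give 12 by exchange, 13 by loss of LiBr, and 14 by the same cycloaddition.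

Step 7. Two processes may go astray. The cationic bridge opening is expected to give both naphthols, and aerobic oxygenation at the crowded para position of 16 (between the side chain and the peri acetal) may stall. Radical coupling or ortho-oxygenation of these very electron-rich phenols may then take over. The fallback replaces the catalytic radical oxidation by a two-electron oxidative dearomatisation; it sets out from cycloadduct 14, isomerised to 15 and 16 as in step 7, and comes back at quinone 17. PhI(OAc)2 (2.2 equiv) in MeOH at 0 °C should convert 15 into the quinone monoketal 2-[(1R)-1-{[tert-butyl(dimethyl)silyl]oxy}-4-methylpent-3-en-1-yl]-4,4-dimethoxy-5,8-bis(methoxymethoxy)naphthalen-1(4H)-one F4, and 16 into the isomeric 3-[(1R)-1-{[tert-butyl(dimethyl)silyl]oxy}-4-methylpent-3-en-1-yl]-4,4-dimethoxy-5,8-bis(methoxymethoxy)naphthalen-1(4H)-one F5, methanol being a small nucleophile for the para carbon. Brief treatment of the mixture with oxalic acid on wet silica in CH2Cl2 should hydrolyse only the ketal and give 17.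

Step 8. Once the naphthazarin is unveiled, aqueous acid may ionise the carbinol carbon, with loss of configuration. It may also protonate the trisubstituted alkene so that the free hydroxyl closes a tetrahydrofuran ring, and acetal cleavage may stop after one MOM group. The fallback separates the two deprotections and keeps the hydroxyl silylated until protic acid is no longer needed; it sets out from quinone 17 and comes back at 18. Me3SiOTf and 2,2'-bipyridyl in CH2Cl2 at 0 °C should exchange each aryl MOM group for a trimethylsilyl group, giving 2-[(1R)-1-{[tert-butyl(dimethyl)silyl]oxy}-4-methylpent-3-en-1-yl]-5,8-bis(trimethylsilyloxy)naphthalene-1,4-dione F6. Adding water hydrolyses F6 to 2-[(1R)-1-{[tert-butyl(dimethyl)silyl]oxy}-4-methylpent-3-en-1-yl]-5,8-dihydroxynaphthalene-1,4-dione F7. HF·pyridine buffered with pyridine in THF at 0 °C should then remove the TBS group and give 18.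

**Further compounds**

F1 | step 6 | 5,6-dibromocyclohex-2-ene-1,4-dione (racemic trans) | O=C1C=CC(=O)C(Br)C1Br
F2 | step 6 | 2,3-dibromobenzene-1,4-diol | Oc1ccc(O)c(Br)c1Br
F3 | step 6 | 2,3-dibromo-1,4-bis(methoxymethoxy)benzene | COCOc1ccc(OCOC)c(Br)c1Br
F4 | step 7 | 2-[(1R)-1-{[tert-butyl(dimethyl)silyl]oxy}-4-methylpent-3-en-1-yl]-4,4-dimethoxy-5,8-bis(methoxymethoxy)naphthalen-1(4H)-one | CC(C)(C)[Si](C)(C)O[C@H](CC=C(C)C)C1=CC(OC)(OC)c2c(OCOC)ccc(OCOC)c2C1=O
F5 | step 7 | 3-[(1R)-1-{[tert-butyl(dimethyl)silyl]oxy}-4-methylpent-3-en-1-yl]-4,4-dimethoxy-5,8-bis(methoxymethoxy)naphthalen-1(4H)-one | CC(C)(C)[Si](C)(C)O[C@H](CC=C(C)C)C1=CC(=O)c2c(OCOC)ccc(OCOC)c2C1(OC)OC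
F6 | step 8 | 2-[(1R)-1-{[tert-butyl(dimethyl)silyl]oxy}-4-methylpent-3-en-1-yl]-5,8-bis(trimethylsilyloxy)naphthalene-1,4-dione | CC(C)(C)[Si](C)(C)O[C@H](CC=C(C)C)C1=CC(=O)c2c(O[Si](C)(C)C)ccc(O[Si](C)(C)C)c2C1=O
F7 | step 8 | 2-[(1R)-1-{[tert-butyl(dimethyl)silyl]oxy}-4-methylpent-3-en-1-yl]-5,8-dihydroxynaphthalene-1,4-dione | CC(C)(C)[Si](C)(C)O[C@H](CC=C(C)C)C1=CC(=O)c2c(O)ccc(O)c2C1=O
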